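**Plan**
Feature: in the 14-membered carbocycle, the C9 carbinol is bonded to C8, the methyl-bearing carbon of the E C7=C8 alkene. This E-2-methylallylic alcohol is what forms when H (to C7) and a carbonyl carbon (to C8) add to the same face of a methyl-capped alkyne.
Cuts, in retrosynthetic order: acetates and C9 silyl ether (protecting-group exchange), C8–C9 (opens the only ring to ynal 25), C2–C3 (diene union), C1–isopropyl together with C2–I (carbomagnesiation–iodination of a C1≡C2 alkyne), C1≡C2 (homologation), C11=C12 (Wittig), C12–CH3 (Grignard).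
Forward: the four carbons of D-tartrate become C12–C13–C14–C1. The chain grows west to C9, then east to the C2 iodide, and takes on the C3–C8 enyne iodide 20. The ring closes in step 15, and three protecting-group steps follow.
Stereochemistry: C13 and C14 come from D-tartaric acid. 11Z comes from the Wittig reaction of an α-alkoxy ketone, 1Z from a magnesium chelate to the C14 alkoxide, 3E from syn methylalumination, and 7E from syn addition in the key step. C9 (S) comes from attack on the Re face of the aldehyde under macrocyclic substrate control.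

Key step: step 15

Remark: cembrane numbering is used (C1 isopropyl; C4, C8, C12 methyl; C9 OH; C13, C14 OAc), and the target SMILES reads 1Z,3E,7E,11Z,9S,13R,14R. C13/C14 are carried through the ring closure as triethylsilyl ethers, not as a ketal. The C14–O bond is dienylic and acid-labile, so every late deprotection uses fluoride.

Step 1
Reactants: 1 dimethyl (4S,5S)-2,2-dimethyl-1,3-dioxolane-4,5-dicarboxylate (dimethyl 2,3-O-isopropylidene-D-tartrate)
Product: 2 (4S,5S)-N4,N5-dimethoxy-N4,N5,2,2-tetramethyl-1,3-dioxolane-4,5-dicarboxamide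
Conditions: MeNH(OMe)·HCl (5 equiv), Me3Al (5 equiv), CH2Cl2, 0 °C to rt
Reagents that add atoms: N,O-dimethylhydroxylamine hydrochloride, CNOC.Cl
Why: Aluminium-amide aminolysis of both esters (Weinreb amide formation) is routine for tartrate acetonides; C13 and C14 are taken unchanged from the chiral pool, and the trans-dioxolane is the thermodynamic isomer, so epimerisation is not a concern.

Step 2
Reactants: 2 bis-Weinreb amide
Product: 3 (4S,5S)-5-acetyl-N-methoxy-N,2,2-trimethyl-1,3-dioxolane-4-carboxamide
Conditions: MeMgBr (1.1 equiv), THF, −20 °C; aq NH4Cl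
Reagents that add atoms: methylmagnesium bromide, C[Mg]Br
Why: Weinreb ketone synthesis; the two amides of C2-symmetric 2 are homotopic, and the chelated magnesium hemiaminal from the first addition persists until work-up and shields the neighbouring amide, a known way to desymmetrise tartaric bis-amides.

Step 3
Reactants: 4 (3-bromopropoxy)(tert-butyl)dimethylsilane
Product: 5 [3-(tert-butyldimethylsilyloxy)propyl]triphenylphosphonium bromide
Conditions: PPh3, MeCN, reflux
Reagents that add atoms: triphenylphosphine, c1ccc(cc1)P(c1ccccc1)c1ccccc1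
Why: SN2 quaternisation of triphenylphosphine by a primary bromide.

Step 4
Reactants: 3 keto amide; 5 phosphonium bromide
Product: 7 (4S,5R)-5-[(2Z)-5-(tert-butyldimethylsilyloxy)pent-2-en-2-yl]-N-methoxy-N,2,2-trimethyl-1,3-dioxolane-4-carboxamide, via phosphonium ylide 6 (not isolated)
Conditions: 5 (1.1 equiv), KN(SiMe3)2 (1.05 equiv), THF, 0 °C; then 3, −78 °C to rt
Reagents that add atoms: none
Why: Wittig olefination of an α-alkoxy methyl ketone with a lithium-free non-stabilised ylide, a class known to give the Z-trisubstituted alkene (new chain cis to the oxygenated carbon C13) under kinetic control; the ketone reacts far faster than the amide at low temperature, and the trans-dioxolane disfavours epimerisation at C13.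

Step 5
Reactants: 7 Z-alkenyl Weinreb amide
Product: 9 tert-butyl({(3Z)-4-[(4R,5R)-5-ethynyl-2,2-dimethyl-1,3-dioxolan-4-yl]pent-3-en-1-yl}oxy)dimethylsilane, via dioxolane carbaldehyde 8 (not isolated)
Conditions: i-Bu2AlH (1.2 equiv), CH2Cl2, −78 °C; then MeOH, K2CO3, dimethyl (1-diazo-2-oxopropyl)phosphonate, −78 °C to rt
Reagents that add atoms: dimethyl (1-diazo-2-oxopropyl)phosphonate (Ohira–Bestmann reagent), COP(=O)(OC)C(=[N+]=[N-])C(C)=O
Why: One-pot Weinreb amide reduction and Seyferth–Gilbert homologation; the α-alkoxy aldehyde is never isolated, and C14 stays on the favoured trans-dioxolane.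

Step 6
Reactants: 9 alkynyl dioxolane
Product: 10 (3Z,5R,6R)-4-methyloct-3-en-7-yne-1,5,6-triol
Conditions: p-TsOH·H2O (0.2 equiv), MeOH, rt to 40 °C
Reagents that add atoms: none
Why: Acid-catalysed transketalisation and methanolysis of the primary silyl ether in one operation; at this stage the C13–O bond is only simply allylic and the C14–O bond propargylic, both next to an electron-withdrawing oxygen, so ionisation should not compete.

Step 7
Reactants: 10 enyne triol
Product: 12 (3Z,5R,6R,7Z)-8-iodo-4-methyl-7-(propan-2-yl)octa-3,7-diene-1,5,6-triol, via chelated alkenylmagnesium alkoxide 11 (not isolated)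
Conditions: i-PrMgCl (6 equiv), CuI (0.3 equiv), THF/Et2O, −20 °C to rt; then I2 in THF to persistent colour, −40 °C; aq Na2S2O3
Reagents that add atoms: isopropylmagnesium chloride, CC(C)[Mg]Cl; iodine, II
Why: Copper-catalysed anti-carbomagnesiation of a terminal propargylic alkoxide places isopropyl on C1 and magnesium on C2, where the C14 alkoxide holds it in a five-membered chelate; iodinolysis with retention therefore puts iodine cis to C14 (1Z), and C13/C14 are not touched.

Step 8
Reactants: 12 iodo triol
Product: 13 (3Z,5R,6R,7Z)-8-iodo-4-methyl-7-(propan-2-yl)-1,5,6-tris(triethylsilyloxy)octa-3,7-diene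
Conditions: Et3SiOTf (3.6 equiv), 2,6-lutidine (5 equiv), CH2Cl2, −78 to 0 °C
Reagents that add atoms: triethylsilyl trifluoromethanesulfonate, CC[Si](CC)(CC)OS(=O)(=O)C(F)(F)F
Why: Silyl triflate silylation reaches the hindered secondary hydroxyls too; it is done before the acid-sensitive diene exists.

Step 9
Reactants: 14 trimethyl(prop-1-yn-1-yl)silane; 15 1-bromobut-2-yne
Product: 17 (hepta-1,5-diyn-1-yl)trimethylsilane, via lithiated silylpropyne 16 (not isolated)
Conditions: n-BuLi, THF, −78 to −20 °C; then 15, −78 °C to rt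
Reagents that add atoms: none
Why: SN2 alkylation of lithiated 1-silylpropyne by a primary propargylic bromide forms C5–C6; the silyl group biases the ambident anion towards propargylic attack.

Step 10
Reactants: 17 silyl diyne
Product: 18 hepta-1,5-diyne
Conditions: K2CO3 (0.2 equiv), MeOH, rt; product kept as a CH2Cl2 solution
Reagents that add atoms: none
Why: Methoxide-induced protiodesilylation of an alkynylsilane.

Step 11
Reactants: 18 hepta-1,5-diyne
Product: 20 (1E)-1-iodo-2-methylhept-1-en-5-yne, via alkenyldimethylalane 19 (not isolated)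
Conditions: Me3Al (2 equiv), Cp2ZrCl2 (0.2 equiv), CH2Cl2, 0 °C to rt; then I2, THF, −30 °C
Reagents that add atoms: trimethylaluminium, C[Al](C)C; iodine, II
Why: Negishi zirconium-catalysed methylalumination adds methyl (C4) and aluminium (C3) syn and is much faster for terminal than for internal alkynes; iodinolysis with retention gives the 3E iodide.

Step 12
Reactants: 13 tris-silylated Z-iodide; 20 E-iodide (1.5 equiv)
Product: 23 (3Z,5R,6R,7Z,9E)-4,10-dimethyl-7-(propan-2-yl)-1,5,6-tris(triethylsilyloxy)pentadeca-3,7,9-trien-13-yne, via alkenyllithium 21 (not isolated), via alkenylzinc bromide 22 (not isolated)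
Conditions: 20, t-BuLi (2 equiv per 20), Et2O, −78 °C; ZnBr2, THF, −78 to 0 °C; then 13, Pd(PPh3)4 (5 mol %), THF, rt
Reagents that add atoms: none
Why: Negishi cross-coupling; iodine–lithium exchange, transmetalation and the zerovalent-palladium-catalysed sp2–sp2 coupling all go with retention and give the 1Z,3E diene, and the C–Li bond of 21 points away from the chain, so it cannot add to the alkyne.

Step 13
Reactants: 23 tris(triethylsilyl) ether
Product: 24 (3Z,5R,6R,7Z,9E)-4,10-dimethyl-7-(propan-2-yl)-5,6-bis(triethylsilyloxy)pentadeca-3,7,9-trien-13-yn-1-ol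
Conditions: HF·pyridine, excess pyridine, THF, −10 to 0 °C, stopped at mono-cleavage
Reagents that add atoms: none
Why: Selective fluoride desilylation; a primary triethylsilyl ether is cleaved much faster than the two hindered secondary ones, and the buffered medium spares the dienylic C14–O bond.

Step 14
Reactants: 24 homoallylic alcohol
Product: 25 (3Z,5R,6R,7Z,9E)-4,10-dimethyl-7-(propan-2-yl)-5,6-bis(triethylsilyloxy)pentadeca-3,7,9-trien-13-ynal
Conditions: Dess–Martin periodinane, NaHCO3, CH2Cl2, 0 °C to rt; used at once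
Reagents that add atoms: none
Why: Buffered Dess–Martin oxidation is the standard near-neutral entry to β,γ-unsaturated aldehydes and avoids the amine base that would move the C11=C12 alkene into conjugation.

Step 15
Reactants: 25 ynal
Product: 26 (1Z,3E,7E,9S,11Z,13R,14R)-13,14-bis(triethylsilyloxy)-9-(triisopropylsilyloxy)cembra-1,3,7,11-tetraene
Conditions: Ni(COD)2 (0.25 equiv), 1,3-dimesitylimidazol-2-ylidene (0.25 equiv, isolated carbene, no added base), i-Pr3SiH (3 equiv), THF, rt; 25 added by syringe pump over 6 h, final 0.003 M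
Reagents that add atoms: triisopropylsilane, CC(C)[SiH](C(C)C)C(C)C
Why: Zerovalent nickel carrying one carbene ligand binds the C7≡C8 alkyne and the C9 aldehyde and couples them oxidatively to a five-membered oxanickelacycle (C8–C9 formed, nickel on C7 and O); σ-bond metathesis with the silane then silylates the oxygen and C7–H reductive elimination releases the product, so H and C9 add syn and C7=C8 is E. The closest known reaction type is the nickel/N-heterocyclic carbene/silane reductive macrocyclisation of ynals to endocyclic E-allylic silyl ethers. The single ring, the 14-membered carbocycle, closes end to end in the endocyclic mode, with tether-bearing C7 remaining next to nickel and methyl-bearing C8 taking the aldehyde carbon. The step needs bond formation at C8 rather than C7 (which would give a 13-membered ring with an exocyclic ethylidene), and this is secured by pairing the smallest alkyne cap with a small carbene, which places the larger tether substituent beside nickel and away from the forming bond. The new C9 stereocentre (S) arises from attack on the Re face of the aldehyde under substrate control: C13 and C14 are relayed through the Z C11=C12 alkene, whose allylic 1,3-strain holds the C10–C9 arm on one side of the folded chain, and this is the least secured element. Chemoselectivity rests on a diene fully substituted at both termini (C1, C4) that binds nickel poorly, on allylic oxygens carried as silyl ethers that zerovalent nickel does not ionise, and on base-free catalyst with slow addition, which should suppress aldehyde conjugation and oligomerisation.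

Step 16
Reactants: 26 macrocyclic tris-silyl ether
Product: 27 (1Z,3E,7E,9S,11Z,13R,14R)-9-(triisopropylsilyloxy)cembra-1,3,7,11-tetraene-13,14-diol
Conditions: HF·pyridine, pyridine, THF, 0 °C to rt
Reagents that add atoms: none
Why: Selective fluoride desilylation; secondary triethylsilyl ethers are far more labile than a secondary triisopropylsilyl ether, and no ionising acid meets the dienylic C14–O bond.

Step 17
Reactants: 27 diol
Product: 28 (1Z,3E,7E,9S,11Z,13R,14R)-9-(triisopropylsilyloxy)cembra-1,3,7,11-tetraene-13,14-diyl diacetate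
Conditions: Ac2O, DMAP (cat.), pyridine, rt
Reagents that add atoms: acetic anhydride, CC(=O)OC(C)=O
Why: DMAP-catalysed acylation of both secondary alcohols at oxygen, so C13 and C14 keep their configuration.

Step 18
Reactants: 28 diacetate silyl ether
Product: 29 target
Conditions: Bu4NF/AcOH (1:1), THF, rt to 40 °C
Reagents that add atoms: none
Why: Fluoride cleavage of the C9 silyl ether; buffering with acetic acid should prevent acetate hydrolysis or migration.

**Compound list**
1 | dimethyl (4S,5S)-2,2-dimethyl-1,3-dioxolane-4,5-dicarboxylate | COC(=O)[C@H]1OC(C)(C)O[C@@H]1C(=O)OC | starting material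
2 | (4S,5S)-N4,N5-dimethoxy-N4,N5,2,2-tetramethyl-1,3-dioxolane-4,5-dicarboxamide | CON(C)C(=O)[C@H]1OC(C)(C)O[C@@H]1C(=O)N(C)OC | intermediate
3 | (4S,5S)-5-acetyl-N-methoxy-N,2,2-trimethyl-1,3-dioxolane-4-carboxamide | CC(=O)[C@H]1OC(C)(C)O[C@@H]1C(=O)N(C)OC | intermediate
4 | (3-bromopropoxy)(tert-butyl)dimethylsilane | CC(C)(C)[Si](C)(C)OCCCBr | starting material
5 | [3-(tert-butyldimethylsilyloxy)propyl]triphenylphosphonium bromide | CC(C)(C)[Si](C)(C)OCCC[P+](c1ccccc1)(c1ccccc1)c1ccccc1.[Br-] | intermediate
6 | [3-(tert-butyldimethylsilyloxy)propylidene]triphenylphosphorane | CC(C)(C)[Si](C)(C)OCCC=P(c1ccccc1)(c1ccccc1)c1ccccc1 | intermediate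
7 | (4S,5R)-5-[(2Z)-5-(tert-butyldimethylsilyloxy)pent-2-en-2-yl]-N-methoxy-N,2,2-trimethyl-1,3-dioxolane-4-carboxamide | CC(C)(C)[Si](C)(C)OCC/C=C(/C)[C@H]1OC(C)(C)O[C@@H]1C(=O)N(C)OC | intermediate
8 | (4S,5R)-5-[(2Z)-5-(tert-butyldimethylsilyloxy)pent-2-en-2-yl]-2,2-dimethyl-1,3-dioxolane-4-carbaldehyde | CC(C)(C)[Si](C)(C)OCC/C=C(/C)[C@H]1OC(C)(C)O[C@@H]1C=O | intermediate
9 | tert-butyl({(3Z)-4-[(4R,5R)-5-ethynyl-2,2-dimethyl-1,3-dioxolan-4-yl]pent-3-en-1-yl}oxy)dimethylsilane | CC(C)(C)[Si](C)(C)OCC/C=C(/C)[C@H]1OC(C)(C)O[C@@H]1C#C | intermediate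
10 | (3Z,5R,6R)-4-methyloct-3-en-7-yne-1,5,6-triol | OCC/C=C(/C)[C@@H](O)[C@H](O)C#C | intermediate
11 | chelated alkenylmagnesium tris-alkoxide (C2–Mg–O14 five-membered ring) | Cl[Mg]OCC/C=C(/C)[C@@H](O[Mg]Cl)[C@@H]1O[Mg]C=C1C(C)C | intermediate
12 | (3Z,5R,6R,7Z)-8-iodo-4-methyl-7-(propan-2-yl)octa-3,7-diene-1,5,6-triol | OCC/C=C(/C)[C@@H](O)[C@H](O)/C(=C\I)C(C)C | intermediate
13 | (3Z,5R,6R,7Z)-8-iodo-4-methyl-7-(propan-2-yl)-1,5,6-tris(triethylsilyloxy)octa-3,7-diene | CC[Si](CC)(CC)OCC/C=C(/C)[C@@H](O[Si](CC)(CC)CC)[C@H](O[Si](CC)(CC)CC)/C(=C\I)C(C)C | intermediate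
14 | trimethyl(prop-1-yn-1-yl)silane | CC#C[Si](C)(C)C | starting material
15 | 1-bromobut-2-yne | CC#CCBr | starting material
16 | [3-(trimethylsilyl)prop-2-yn-1-yl]lithium | [Li]CC#C[Si](C)(C)C | intermediate
17 | (hepta-1,5-diyn-1-yl)trimethylsilane | CC#CCCC#C[Si](C)(C)C | intermediate
18 | hepta-1,5-diyne | CC#CCCC#C | intermediate
19 | dimethyl[(1E)-2-methylhept-1-en-5-yn-1-yl]alane | CC#CCC/C(C)=C/[Al](C)C | intermediate
20 | (1E)-1-iodo-2-methylhept-1-en-5-yne | CC#CCC/C(C)=C/I | intermediate
21 | [(1E)-2-methylhept-1-en-5-yn-1-yl]lithium | CC#CCC/C(C)=C/[Li] | intermediate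
22 | bromo[(1E)-2-methylhept-1-en-5-yn-1-yl]zinc | CC#CCC/C(C)=C/[Zn]Br | intermediate
23 | (3Z,5R,6R,7Z,9E)-4,10-dimethyl-7-(propan-2-yl)-1,5,6-tris(triethylsilyloxy)pentadeca-3,7,9-trien-13-yne | CC[Si](CC)(CC)OCC/C=C(/C)[C@@H](O[Si](CC)(CC)CC)[C@H](O[Si](CC)(CC)CC)/C(=C\C=C(/C)CCC#CC)C(C)C | intermediate
24 | (3Z,5R,6R,7Z,9E)-4,10-dimethyl-7-(propan-2-yl)-5,6-bis(triethylsilyloxy)pentadeca-3,7,9-trien-13-yn-1-ol | OCC/C=C(/C)[C@@H](O[Si](CC)(CC)CC)[C@H](O[Si](CC)(CC)CC)/C(=C\C=C(/C)CCC#CC)C(C)C | intermediate
25 | (3Z,5R,6R,7Z,9E)-4,10-dimethyl-7-(propan-2-yl)-5,6-bis(triethylsilyloxy)pentadeca-3,7,9-trien-13-ynal | O=CC/C=C(/C)[C@@H](O[Si](CC)(CC)CC)[C@H](O[Si](CC)(CC)CC)/C(=C\C=C(/C)CCC#CC)C(C)C | intermediate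
26 | (1Z,3E,7E,9S,11Z,13R,14R)-13,14-bis(triethylsilyloxy)-9-(triisopropylsilyloxy)cembra-1,3,7,11-tetraene | CC[Si](CC)(CC)O[C@@H]1/C(C)=C\C[C@H](O[Si](C(C)C)(C(C)C)C(C)C)/C(C)=C/CC/C(C)=C/C=C(/C(C)C)[C@H]1O[Si](CC)(CC)CC | intermediate
27 | (1Z,3E,7E,9S,11Z,13R,14R)-9-(triisopropylsilyloxy)cembra-1,3,7,11-tetraene-13,14-diol | O[C@@H]1/C(C)=C\C[C@H](O[Si](C(C)C)(C(C)C)C(C)C)/C(C)=C/CC/C(C)=C/C=C(/C(C)C)[C@H]1O | intermediate
28 | (1Z,3E,7E,9S,11Z,13R,14R)-9-(triisopropylsilyloxy)cembra-1,3,7,11-tetraene-13,14-diyl diacetate | CC(=O)O[C@@H]1/C(C)=C\C[C@H](O[Si](C(C)C)(C(C)C)C(C)C)/C(C)=C/CC/C(C)=C/C=C(/C(C)C)[C@H]1OC(C)=O | intermediate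
29 | target | CC(=O)O[C@@H]1/C(C)=C\C[C@H](O)/C(C)=C/CC/C(C)=C/C=C(/C(C)C)[C@H]1OC(C)=O | target

**Count and risks**
Total steps: 18. Longest linear sequence: 14 (steps 1, 2, 4–8, 12–18).

Step 15. The aldehyde faces may be poorly differentiated, because C9 is controlled only by the fold of the forming ring. Material may also be lost through conjugation of the aldehyde.
- The fallback sets out from 26 and comes back at 29.
- The unseparated mixture of 26 and the 9R macrocyclic tris-silyl ether F1 is taken through the conditions of steps 16 to 18. This passes through the 9R diol F2 and the 9R diacetate silyl ether F3 and gives 29 mixed with its 9-epimer F4.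
- Dess–Martin periodinane with NaHCO3 converts both C9 alcohols into the single 9-oxo diacetate F5.
- Corey–Bakshi–Shibata reduction of F5 with (R)-2-methyl-CBS-oxazaborolidine and catecholborane in toluene at −78 °C treats the C8 alkenyl side as the large group. It should deliver hydride to give the 9S alcohol 29 under reagent control.

Step 7. The poorly soluble tris-alkoxide may react sluggishly. Deprotonation of the terminal alkyne, β-hydride transfer from the isopropylcopper species, and iodoetherification during the quench may all compete.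
- The fallback sets out from 10 and comes back at 23. It needs no free alkoxide and bypasses steps 7, 8 and 12.
- Triol 10 is persilylated (Et3SiOTf, 2,6-lutidine) to the tris(triethylsilyl) enyne F6.
- The acetylide of F6 (n-BuLi) is sulfenylated with PhSSPh to the alkynyl phenyl sulfide F7.
- The organocopper reagent from i-PrMgCl and CuBr·SMe2 adds syn across the sulfur-activated alkyne, with copper next to sulfur and isopropyl on C1. Protonation gives the Z alkenyl sulfide F8, in which sulfur is cis to C14.
- NiCl2(dppp)-catalysed Kumada coupling of the C–S bond with the alkenylmagnesium bromide F9 (from 21 and MgBr2) proceeds with retention and gives 23.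

Step 4. Z selectivity may erode, the basic ylide may enolise the ketone, or the ylide may attack the amide.
- The fallback sets out from 2 and comes back at 10. It builds the Z alkene by chelate control instead of by olefination.
- Both amides of 2 are reduced with i-Bu2AlH to the dioxolane dicarbaldehyde F10. This is homologated in the same flask with the Ohira–Bestmann reagent and K2CO3 to the C2-symmetric diethynyl dioxolane F11.
- Acid methanolysis of F11 gives the diynediol F12.
- A limited charge of MeMgBr with CuI carbomagnesiates one of the two homotopic propargylic alkoxide units anti. This gives the chelated methyl-substituted alkenylmagnesium alkoxide F13, with methyl on C12 and magnesium on C11 cis to C13.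
- F13 opens oxirane to give 10, and unreacted F12 is recycled.

**Further compounds**
F1 | step 15 | (9R)-epimer of macrocyclic tris-silyl ether 26 | CC[Si](CC)(CC)O[C@@H]1/C(C)=C\C[C@@H](O[Si](C(C)C)(C(C)C)C(C)C)/C(C)=C/CC/C(C)=C/C=C(/C(C)C)[C@H]1O[Si](CC)(CC)CC
F2 | step 15 | (9R)-epimer of diol 27 | O[C@@H]1/C(C)=C\C[C@@H](O[Si](C(C)C)(C(C)C)C(C)C)/C(C)=C/CC/C(C)=C/C=C(/C(C)C)[C@H]1O
F3 | step 15 | (9R)-epimer of diacetate silyl ether 28 | CC(=O)O[C@@H]1/C(C)=C\C[C@@H](O[Si](C(C)C)(C(C)C)C(C)C)/C(C)=C/CC/C(C)=C/C=C(/C(C)C)[C@H]1OC(C)=O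
F4 | step 15 | 9-epimer of the target | CC(=O)O[C@@H]1/C(C)=C\C[C@@H](O)/C(C)=C/CC/C(C)=C/C=C(/C(C)C)[C@H]1OC(C)=O
F5 | step 15 | (1Z,3E,7E,11Z,13R,14R)-9-oxocembra-1,3,7,11-tetraene-13,14-diyl diacetate | CC(=O)O[C@@H]1/C(C)=C\CC(=O)/C(C)=C/CC/C(C)=C/C=C(/C(C)C)[C@H]1OC(C)=O
F6 | step 7 | (3Z,5R,6R)-4-methyl-1,5,6-tris(triethylsilyloxy)oct-3-en-7-yne | CC[Si](CC)(CC)OCC/C=C(/C)[C@@H](O[Si](CC)(CC)CC)[C@H](O[Si](CC)(CC)CC)C#C
F7 | step 7 | (3Z,5R,6R)-4-methyl-8-(phenylsulfanyl)-1,5,6-tris(triethylsilyloxy)oct-3-en-7-yne | CC[Si](CC)(CC)OCC/C=C(/C)[C@@H](O[Si](CC)(CC)CC)[C@H](O[Si](CC)(CC)CC)C#CSc1ccccc1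
F8 | step 7 | (3Z,5R,6R,7Z)-4-methyl-8-(phenylsulfanyl)-7-(propan-2-yl)-1,5,6-tris(triethylsilyloxy)octa-3,7-diene | CC[Si](CC)(CC)OCC/C=C(/C)[C@@H](O[Si](CC)(CC)CC)[C@H](O[Si](CC)(CC)CC)/C(=C\Sc1ccccc1)C(C)C
F9 | step 7 | bromo[(1E)-2-methylhept-1-en-5-yn-1-yl]magnesium | CC#CCC/C(C)=C/[Mg]Br
F10 | step 4 | (4S,5S)-2,2-dimethyl-1,3-dioxolane-4,5-dicarbaldehyde | O=C[C@H]1OC(C)(C)O[C@@H]1C=O
F11 | step 4 | (4R,5R)-4,5-diethynyl-2,2-dimethyl-1,3-dioxolane | C#C[C@H]1OC(C)(C)O[C@@H]1C#C
F12 | step 4 | (3R,4R)-hexa-1,5-diyne-3,4-diol | C#C[C@@H](O)[C@H](O)C#C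
F13 | step 4 | chelated methyl-substituted alkenylmagnesium alkoxide (C11–Mg–O13 five-membered ring) | C#C[C@@H](O[Mg]Br)[C@@H]1O[Mg]C=C1C
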